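**Retrosynthetic overview**
1. Target ⇒ last-step ring contraction: a trans-fused 4-chloro-tetrahydroazulen-5-one undergoes a hydroxide-triggered quasi-Favorskii 1,2-shift that makes the cyclohexene, the acid and the bond between the two quaternary carbons.
2. Chloro ketone ⇒ cycloheptenone (enolate chlorination); styryl ⇒ vinyl (Heck); seven-membered ring ⇒ group-selective ring-closing metathesis of a 1,1-divinyl ketone triene, which sets the ethyl/styryl quaternary carbon.
3. Triene ⇒ Michael addition of the enolate of 3-ethenyl-3-ethylhept-1-en-4-one to a trans-4,5-disubstituted 2-ethylcyclopentenone (sets the ring-fusion carbon; enolate kept as silyl enol ether).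
4. Cyclopentenone ⇒ (S)-4-silyloxycyclopentenone (alkenyl addition/methylation/elimination, α-iodination, Negishi ethylation); divinyl ketone ⇒ methyl propanoate, vinyl Grignard, butanenitrile.
5. Ring order: cyclopentane (present from the start) → seven-membered carbocycle (metathesis) → six-membered ring (contraction).

Assumption: the CH(Et) centre next to the seven-ring ketone (formed in step 7, flattened in step 10) is carried as a mixture of epimers and is left unspecified in the SMILES of 17–19 and 21.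

**Route**

Step 1
Reactants: 1 methyl propanoate
Product: 2 3-ethylpenta-1,4-dien-3-ol
Conditions: CH2=CHMgBr (2.3 equiv), THF, −20 → 25 °C; aq NH4Cl
Reagents that add atoms: vinylmagnesium bromide, C=C[Mg]Br
Why: Double Grignard addition to an ester gives the tertiary divinyl carbinol, which has no stereocentre.

Step 2
Reactants: 2 3-ethylpenta-1,4-dien-3-ol
Product: 3 5-bromo-3-ethylpenta-1,3-diene (E/Z mixture)
Conditions: PBr3 (0.4 equiv), pyridine (cat.), Et2O, −10 → 0 °C
Reagents that add atoms: phosphorus tribromide, BrP(Br)Br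
Why: Bromination of the tertiary bis-allylic alcohol goes with allylic transposition (SN2'-type substitution) to the conjugated primary bromide, whose alkene geometry is irrelevant because the derived zinc reagent is fluxional.

Step 3
Reactants: 3 5-bromo-3-ethylpenta-1,3-diene, 4 butanenitrile
Product: 7 3-ethenyl-3-ethylhept-1-en-4-one, via allylic zinc bromide 5 (not isolated), via zinc ketiminate 6 (not isolated)
Conditions: Zn dust, LiCl, THF, 0 °C; 4, 0 → 25 °C; 1 M HCl, 25 °C
Reagents that add atoms: zinc, [Zn] (into 5 and 6); water, O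
Why: Barbier-type addition of the pentadienylzinc reagent to the nitrile through a six-membered SE2' transition state bonds the central ethyl-bearing carbon to the nitrile carbon (as prenylzinc reagents do), and hydrolysis of the ketiminate gives the achiral α-quaternary ketone.

Step 4
Reactants: 8 (4S)-4-[(tert-butyldimethylsilyl)oxy]cyclopent-2-en-1-one, 9 2-bromobut-1-ene
Product: 13 (4R,5S)-4-(but-1-en-2-yl)-5-methylcyclopent-2-en-1-one, via Grignard reagent 10 (not isolated), via magnesium enolate 11 (not isolated), via silyloxy ketone 12 (not isolated)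
Conditions: 9, Mg, THF, 25 °C; CuBr·SMe2 (10 mol %), 8, THF, −78 °C; MeI, DMPU, −78 → −20 °C; DBU, 0 °C, 30 min
Reagents that add atoms: magnesium, [Mg] (into 10 and 11); iodomethane, CI
Why: Copper-catalysed conjugate addition anti to the silyloxy group sets C-4, methylation of the regiodefined enolate anti to the new alkenyl group sets C-5 (three-component coupling), and E1cB loss of silanolate gives the transposed enone.

Step 5
Reactants: 13 (4R,5S)-4-(but-1-en-2-yl)-5-methylcyclopent-2-en-1-one
Product: 14 (4S,5S)-4-(but-1-en-2-yl)-2-iodo-5-methylcyclopent-2-en-1-one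
Conditions: I2 (1.5 equiv), pyridine/CH2Cl2 1:1, 0 → 25 °C
Reagents that add atoms: iodine, [I][I]
Why: Johnson α-iodination (pyridine conjugate addition, enolate iodination, E1cB) touches no stereocentre; the C-4 descriptor changes only through priorities.

Step 6
Reactants: 14 (4S,5S)-4-(but-1-en-2-yl)-2-iodo-5-methylcyclopent-2-en-1-one
Product: 15 (4R,5S)-4-(but-1-en-2-yl)-2-ethyl-5-methylcyclopent-2-en-1-one
Conditions: Et2Zn (1.5 equiv), PdCl2(dppf) (5 mol %), THF, 0 → 25 °C; aq NH4Cl
Reagents that add atoms: diethylzinc, CC[Zn]CC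
Why: Negishi coupling of the α-iodo enone, with dppf favouring reductive elimination over β-hydride elimination, installs the α-ethyl group without touching a stereocentre.

Step 7
Reactants: 7 3-ethenyl-3-ethylhept-1-en-4-one, 15 (4R,5S)-4-(but-1-en-2-yl)-2-ethyl-5-methylcyclopent-2-en-1-one
Product: 18 5-[(1S,4S,5R)-5-(but-1-en-2-yl)-3-[(tert-butyldimethylsilyl)oxy]-2-ethyl-4-methylcyclopent-2-en-1-yl]-3-ethenyl-3-ethylhept-1-en-4-one (C-5 epimers), via ketone lithium enolate 16 (not isolated), via adduct lithium enolate 17 (not isolated)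
Conditions: 7 (1.2 equiv), LiN(i-Pr)2, THF, −78 °C; 15, −78 → −40 °C; TBSCl, DMPU, −40 → 0 °C
Reagents that add atoms: lithium diisopropylamide, [Li]N(C(C)C)C(C)C (Li into 16 and 17); tert-butyldimethylsilyl chloride, CC(C)(C)[Si](C)(C)Cl
Why: Michael addition of the only possible (Z)-lithium enolate of 7 to the enone anti to the butenyl group sets the future ring-fusion carbon trans, and O-silylation of the regiodefined adduct enolate masks the cyclopentanone for steps 8–10.

Step 8
Reactants: 18 triene silyl enol ether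
Product: 19 (1S,3aS,6S,8aR)-2-[(tert-butyldimethylsilyl)oxy]-6-ethenyl-3,4,6,8-tetraethyl-1-methyl-3a,4,6,8a-tetrahydroazulen-5(1H)-one (C-4 epimers)
Conditions: RuCl2(=CHPh)(PCy3)(L) (5 mol %; L = (4R,5R)-1,3-bis(2-isopropylphenyl)-4,5-diphenylimidazolidin-2-ylidene), NaI, THF, 40 °C
Reagents that add atoms: none
Why: Asymmetric ring-closing metathesis in which the chiral carbene ligand on ruthenium selects one of the two diastereotopic vinyl groups to close onto the 1,1-disubstituted alkene forms the trans-fused cycloheptenone and sets the quaternary carbon with the remaining vinyl group cis to H-3a.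

Step 9
Reactants: 19 vinyl cycloheptenone, 20 iodobenzene
Product: 21 (1S,3aS,6S,8aR)-2-[(tert-butyldimethylsilyl)oxy]-3,4,6,8-tetraethyl-1-methyl-6-[(E)-2-phenylethenyl]-3a,4,6,8a-tetrahydroazulen-5(1H)-one (C-4 epimers)
Conditions: 20 (1.5 equiv), Pd(OAc)2 (5 mol %), Bu4NBr, K2CO3, DMF, 80 °C
Reagents that add atoms: none
Why: Mizoroki–Heck arylation of the only monosubstituted alkene gives the (E)-styryl group exclusively, because β-hydride elimination cannot occur toward the quaternary carbon.

Step 10
Reactants: 21 styryl cycloheptenone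
Product: 25 (1S,3S,3aR,4R,5S,7aR)-3,4,5,7-tetraethyl-1-methyl-2-oxo-5-[(E)-2-phenylethenyl]-2,3,3a,4,5,7a-hexahydro-1H-indene-4-carboxylic acid, via lithium enolate 22 (not isolated), via chloro ketone 23 (not isolated), via silyl enol ether acid 24 (not isolated)
Conditions: LiN(i-Pr)2, THF, −78 → −20 °C; C2Cl6, −78 → 0 °C; KOH (10 equiv), H2O/t-BuOH, 25 °C then 60 °C; 1 M HCl to pH 3, 0 °C
Reagents that add atoms: lithium diisopropylamide, [Li]N(C(C)C)C(C)C (Li into 22); hexachloroethane, ClC(Cl)(Cl)C(Cl)(Cl)Cl (Cl into 23); potassium hydroxide, [K+].[OH-]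
Why: Proposed new method: a one-flask enolate chlorination and hydroxide-triggered semibenzilic (quasi-Favorskii) ring contraction, in which the only enolisable position is chlorinated anti to the cyclopentene branch at C-3a, hydroxide adds to the ketone that has no α'-hydrogen, and the doubly allylic quaternary ring carbon migrates antiperiplanar to the leaving chloride (inversion at the chlorinated carbon, retention at the migrating carbon) to give the cyclohexene acid with both quaternary centres set, after which warm hydroxide cleaves the silyl enol ether and equilibrates the two ketone α-centres to the all-trans cyclopentanone; the closest known reaction type is the quasi-Favorskii rearrangement of α-halo ketones lacking α'-hydrogens, not yet shown for a tertiary chloride with an all-carbon quaternary migrating centre.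

**Compound list**
1 | methyl propanoate | CCC(=O)OC | starting material
2 | 3-ethylpenta-1,4-dien-3-ol | CCC(O)(C=C)C=C | intermediate
3 | 5-bromo-3-ethylpenta-1,3-diene (E/Z mixture) | C=CC(CC)=CCBr | intermediate
4 | butanenitrile | CCCC#N | starting material
5 | bromo(3-ethylpenta-2,4-dien-1-yl)zinc | C=CC(CC)=CC[Zn]Br | intermediate
6 | bromozinc salt of 3-ethenyl-3-ethylhept-1-en-4-imine | CCCC(=N[Zn]Br)C(CC)(C=C)C=C | intermediate
7 | 3-ethenyl-3-ethylhept-1-en-4-one | CCCC(=O)C(CC)(C=C)C=C | intermediate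
8 | (4S)-4-[(tert-butyldimethylsilyl)oxy]cyclopent-2-en-1-one | O=C1C=C[C@@H](O[Si](C)(C)C(C)(C)C)C1 | starting material
9 | 2-bromobut-1-ene | CCC(Br)=C | starting material
10 | bromo(but-1-en-2-yl)magnesium | CCC(=C)[Mg]Br | intermediate
11 | bromomagnesium (3R,4S)-3-(but-1-en-2-yl)-4-[(tert-butyldimethylsilyl)oxy]cyclopent-1-en-1-olate | CCC(=C)[C@@H]1[C@@H](O[Si](C)(C)C(C)(C)C)CC(O[Mg]Br)=C1 | intermediate
12 | (2S,3R,4S)-3-(but-1-en-2-yl)-4-[(tert-butyldimethylsilyl)oxy]-2-methylcyclopentan-1-one | CCC(=C)[C@@H]1[C@@H](O[Si](C)(C)C(C)(C)C)CC(=O)[C@H]1C | intermediate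
13 | (4R,5S)-4-(but-1-en-2-yl)-5-methylcyclopent-2-en-1-one | CCC(=C)[C@@H]1C=CC(=O)[C@H]1C | intermediate
14 | (4S,5S)-4-(but-1-en-2-yl)-2-iodo-5-methylcyclopent-2-en-1-one | CCC(=C)[C@@H]1C=C(I)C(=O)[C@H]1C | intermediate
15 | (4R,5S)-4-(but-1-en-2-yl)-2-ethyl-5-methylcyclopent-2-en-1-one | CCC(=C)[C@@H]1C=C(CC)C(=O)[C@H]1C | intermediate
16 | lithium (Z)-enolate of 7 (lithium 3-ethenyl-3-ethylhepta-1,4-dien-4-olate) | CC/C=C(\O[Li])C(CC)(C=C)C=C | intermediate
17 | lithium enolate of the Michael adduct (enolate oxygen on the cyclopentene, side chain trans to butenyl) | CCC(=C)[C@@H]1[C@@H](C(CC)C(=O)C(CC)(C=C)C=C)C(CC)=C(O[Li])[C@H]1C | intermediate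
18 | 5-[(1S,4S,5R)-5-(but-1-en-2-yl)-3-[(tert-butyldimethylsilyl)oxy]-2-ethyl-4-methylcyclopent-2-en-1-yl]-3-ethenyl-3-ethylhept-1-en-4-one | CCC(=C)[C@@H]1[C@@H](C(CC)C(=O)C(CC)(C=C)C=C)C(CC)=C(O[Si](C)(C)C(C)(C)C)[C@H]1C | intermediate
19 | (1S,3aS,6S,8aR)-2-[(tert-butyldimethylsilyl)oxy]-6-ethenyl-3,4,6,8-tetraethyl-1-methyl-3a,4,6,8a-tetrahydroazulen-5(1H)-one (trans ring fusion) | CCC1=C[C@@](C=C)(CC)C(=O)C(CC)[C@@H]2[C@@H]1[C@H](C)C(O[Si](C)(C)C(C)(C)C)=C2CC | intermediate
20 | iodobenzene | Ic1ccccc1 | starting material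
21 | (1S,3aS,6S,8aR)-2-[(tert-butyldimethylsilyl)oxy]-3,4,6,8-tetraethyl-1-methyl-6-[(E)-2-phenylethenyl]-3a,4,6,8a-tetrahydroazulen-5(1H)-one | CCC1=C[C@@](/C=C/c3ccccc3)(CC)C(=O)C(CC)[C@@H]2[C@@H]1[C@H](C)C(O[Si](C)(C)C(C)(C)C)=C2CC | intermediate
22 | lithium enolate of 21 (C-4/C-5 enolate) | CCC1=C[C@@](/C=C/c3ccccc3)(CC)C(O[Li])=C(CC)[C@@H]2[C@@H]1[C@H](C)C(O[Si](C)(C)C(C)(C)C)=C2CC | intermediate
23 | (1S,3aR,4R,6S,8aS)-2-[(tert-butyldimethylsilyl)oxy]-4-chloro-3,4,6,8-tetraethyl-1-methyl-6-[(E)-2-phenylethenyl]-3a,4,6,8a-tetrahydroazulen-5(1H)-one (Cl cis to H-3a) | CCC1=C[C@@](/C=C/c3ccccc3)(CC)C(=O)[C@@](Cl)(CC)[C@@H]2[C@@H]1[C@H](C)C(O[Si](C)(C)C(C)(C)C)=C2CC | intermediate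
24 | (1S,3aR,4R,5S,7aR)-2-[(tert-butyldimethylsilyl)oxy]-3,4,5,7-tetraethyl-1-methyl-5-[(E)-2-phenylethenyl]-3a,4,5,7a-tetrahydro-1H-indene-4-carboxylic acid | CCC1=C[C@@](/C=C/c3ccccc3)(CC)[C@](CC)(C(=O)O)[C@@H]2[C@@H]1[C@H](C)C(O[Si](C)(C)C(C)(C)C)=C2CC | intermediate
25 | (1S,3S,3aR,4R,5S,7aR)-3,4,5,7-tetraethyl-1-methyl-2-oxo-5-[(E)-2-phenylethenyl]-2,3,3a,4,5,7a-hexahydro-1H-indene-4-carboxylic acid | CCC1=C[C@@](/C=C/c2ccccc2)(CC)[C@](CC)(C(=O)O)[C@@H]2[C@@H]1[C@H](C)C(=O)[C@H]2CC | target

**Step count and risks**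

Total: 10 steps. Longest linear sequence: 7 steps (steps 4–10, from 8). Steps 1–3 are a three-step side branch.

Step 7 (Michael addition). A hindered ketone enolate must add to an α-ethyl enone whose bis-allylic C-4 hydrogen is acidic, so proton transfer or 1,2-addition may win. The fallback sets out from 7 and comes back at 18. Ketone 7 is converted (LiN(i-Pr)2, then TBSCl) into its silyl enol ether, tert-butyl{[(4Z)-3-ethenyl-3-ethylhepta-1,4-dien-4-yl]oxy}dimethylsilane F1. A Mukaiyama–Michael reaction of this with 15 under catalytic Tf2NH in CH2Cl2 at −78 °C, with silyl transfer, gives 18 directly under non-basic conditions.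

Step 8 (group-selective metathesis). The choice between the two vinyl groups rests on catalyst control in an already chiral substrate; the ligand antipode may prove mismatched and the selectivity low. The fallback sets out from 7 and comes back at 21, so that no vinyl selection is needed.
- Mono-Heck arylation of 7 with 20 (Pd(OAc)2, Bu4NBr, K2CO3) gives racemic (E)-3-ethenyl-3-ethyl-1-phenylhept-1-en-4-one F2.
- Its lithium enolate is added to 15 and silylated as in step 7. This gives the adduct with the wanted quaternary configuration F3 and the quaternary-carbon epimer F4, which are separated by chromatography.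
- Ring closure of F3 with the second-generation Grubbs catalyst RuCl2(=CHPh)(PCy3)(H2IMes), which has only one vinyl group to use, gives 21.

Step 10 (proposed new ring contraction). Hydroxide may instead cause elimination of HCl toward the ethyl group, substitution, or early loss of the silyl group followed by cyclopropane formation from the freed enolate. The fallback uses known reactions; it sets out from 21 and comes back at 25.
- 21 is chlorinated as above and chloro ketone 23 is isolated.
- LiAlH4 (Et2O, −78 °C) reduces the ketone to the chlorohydrin F5.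
- AgOTf with 2,6-di-tert-butylpyridine (CH2Cl2, −20 °C) brings about the silver-assisted halohydrin semipinacol ring contraction, with the same anti 1,2-shift, to the ring-contracted aldehyde F6.
- 1 M HCl/THF hydrolyses the silyl enol ether to the keto aldehyde F7.
- Pinnick oxidation (NaClO2, NaH2PO4, 2-methylbut-2-ene, t-BuOH/H2O) gives 25.

Further compounds
F1 | step 7 | tert-butyl{[(4Z)-3-ethenyl-3-ethylhepta-1,4-dien-4-yl]oxy}dimethylsilane | CC/C=C(\O[Si](C)(C)C(C)(C)C)C(CC)(C=C)C=C
F2 | step 8 | (E)-3-ethenyl-3-ethyl-1-phenylhept-1-en-4-one (racemic) | CCCC(=O)C(CC)(C=C)/C=C/c1ccccc1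
F3 | step 8 | silyl enol ether Michael adduct of F2 and 15 with the quaternary configuration that leads to 21 | CCC(=C)[C@@H]1[C@@H](C(CC)C(=O)[C@](CC)(C=C)/C=C/c2ccccc2)C(CC)=C(O[Si](C)(C)C(C)(C)C)[C@H]1C
F4 | step 8 | quaternary-carbon epimer of F3 | CCC(=C)[C@@H]1[C@@H](C(CC)C(=O)[C@@](CC)(C=C)/C=C/c2ccccc2)C(CC)=C(O[Si](C)(C)C(C)(C)C)[C@H]1C
F5 | step 10 | chlorohydrin from reduction of 23 (carbinol epimers) | CCC1=C[C@@](/C=C/c3ccccc3)(CC)C(O)[C@@](Cl)(CC)[C@@H]2[C@@H]1[C@H](C)C(O[Si](C)(C)C(C)(C)C)=C2CC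
F6 | step 10 | ring-contracted aldehyde with silyl enol ether (4-formyl analogue of 24) | CCC1=C[C@@](/C=C/c3ccccc3)(CC)[C@](CC)(C=O)[C@@H]2[C@@H]1[C@H](C)C(O[Si](C)(C)C(C)(C)C)=C2CC
F7 | step 10 | keto aldehyde (4-formyl analogue of 25) | CCC1=C[C@@](/C=C/c2ccccc2)(CC)[C@](CC)(C=O)[C@@H]2[C@@H]1[C@H](C)C(=O)[C@H]2CC
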